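## Retrosynthetic overview

1. Last step: both 2-aminoimidazoles are unmasked from imidazo[1,2-a]pyrimidines with hydrazine, so the basic rings are carried neutral and masked.
2. Key disconnection: the cyclobutane is cut into two near-equal halves, a masked clathrodin (pyrrole amide, 20 heavy atoms) and a masked hymenidin (4-bromopyrrole amide, 21 heavy atoms). They are joined by a crossed head-to-head [2+2] photocycloaddition that sets the all-trans relative configuration; the absolute configuration is then fixed by resolving the protected heterodimer.
3. Each half is an amide between one common (E)-heteroaryl-allylamine and 2-trichloroacetylpyrrole or its 4-bromo derivative, both made from pyrrole.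
4. The allylamine comes from a Suzuki coupling of 3-bromoimidazo[1,2-a]pyrimidine with the (E)-vinylboronate of Boc-propargylamine.
5. Ring order: imidazo[1,2-a]pyrimidine (2-aminopyrimidine + chloroacetaldehyde), then cyclobutane ([2+2]), then 2-aminoimidazoles by pyrimidine cleavage; the pyrrole rings are bought intact.

Assumption: the target is handled after HPLC as its bis-trifluoroacetate salt; the free base is drawn.

## Route

Step 1
Reactants: 1, 2-aminopyrimidine; 2, chloroacetaldehyde
Product: 3, imidazo[1,2-a]pyrimidine
Conditions: ClCH2CHO (50% aq.), NaHCO3, EtOH, reflux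
Reagents that add atoms: none (all atoms come from 1 and 2)
Why: Tschitschibabin-type cyclocondensation, in which the ring nitrogen is alkylated by the CH2Cl carbon and the exocyclic NH2 condenses with the aldehyde to close the imidazole ring.

Step 2
Reactants: 3, imidazo[1,2-a]pyrimidine
Product: 4, 3-bromoimidazo[1,2-a]pyrimidine
Conditions: NBS (1.05 equiv), CHCl3, 0 °C to rt
Reagents that add atoms: N-bromosuccinimide, O=C1CCC(=O)N1Br
Why: Electrophilic aromatic bromination occurs at C3, the most nucleophilic position of the imidazole half.

Step 3
Reactants: 5, propargylamine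
Product: 6, tert-butyl prop-2-yn-1-ylcarbamate (N-Boc-propargylamine)
Conditions: Boc2O, Et3N, CH2Cl2, 0 °C to rt
Reagents that add atoms: di-tert-butyl dicarbonate, CC(C)(C)OC(=O)OC(=O)OC(C)(C)C
Why: Standard carbamate protection of a primary amine, so that the nitrogen does not interfere with hydroboration or palladium.

Step 4
Reactants: 6, N-Boc-propargylamine
Product: 7, tert-butyl (E)-[3-(4,4,5,5-tetramethyl-1,3,2-dioxaborolan-2-yl)allyl]carbamate
Conditions: HBpin (1.5 equiv), Cp2Zr(H)Cl (10 mol%), Et3N (10 mol%), neat, 60 °C
Reagents that add atoms: pinacolborane, CC1(C)OBOC1(C)C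
Why: Zirconium-catalysed hydroboration of the terminal alkyne is a syn, anti-Markovnikov addition and gives only the (E)-alkenylboronate.

Step 5
Reactants: 4, 3-bromoimidazo[1,2-a]pyrimidine; 7, the (E)-alkenyl pinacol boronate
Product: 8, tert-butyl (E)-[3-(imidazo[1,2-a]pyrimidin-3-yl)allyl]carbamate
Conditions: Pd(dppf)Cl2 (5 mol%), K2CO3, dioxane/H2O 4:1, 85 °C
Reagents that add atoms: none
Why: Suzuki–Miyaura coupling of a heteroaryl bromide with an alkenylboronate proceeds with retention of the E geometry, and the Boc group is stable to aqueous carbonate.

Step 6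
Reactants: 8, the Boc-protected allylamine
Product: 9, (E)-3-(imidazo[1,2-a]pyrimidin-3-yl)prop-2-en-1-amine, isolated as the free base
Conditions: 4 M HCl/dioxane, CH2Cl2, 0 °C to rt; then Amberlyst A-21 (weakly basic resin), MeOH, filter and concentrate; used at once
Reagents that add atoms: none
Why: Acidolytic Boc cleavage (loss of isobutene and CO2) gives the amine hydrochloride, and neutralisation on the resin releases the free primary amine, which is split into two portions, one for each half.

Step 7
Reactants: 10, pyrrole; 11, trichloroacetyl chloride
Product: 12, 2-(trichloroacetyl)pyrrole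
Conditions: Et2O, rt; then aq. K2CO3
Reagents that add atoms: none (all atoms come from 10 and 11)
Why: Uncatalysed Friedel–Crafts acylation of pyrrole is selective for C2 and gives a shelf-stable acyl donor.

Step 8
Reactants: 12, 2-(trichloroacetyl)pyrrole
Product: 13, 4-bromo-2-(trichloroacetyl)pyrrole
Conditions: Br2 (1.0 equiv), CHCl3, −10 °C to rt
Reagents that add atoms: bromine, BrBr
Why: Electrophilic bromination is directed to C4 by the electron-withdrawing 2-acyl group, and one equivalent of Br2 stops at the monobromide.

Step 9
Reactants: 9, the free allylamine; 12, 2-(trichloroacetyl)pyrrole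
Product: 14, (E)-N-[3-(imidazo[1,2-a]pyrimidin-3-yl)allyl]-1H-pyrrole-2-carboxamide (masked clathrodin)
Conditions: Et3N (1.2 equiv), MeCN, rt
Reagents that add atoms: none
Why: Haloform-type acyl transfer, in which the primary amine displaces CCl3− (lost as CHCl3) to give the amide without protecting the pyrrole NH.

Step 10
Reactants: 9, the free allylamine; 13, 4-bromo-2-(trichloroacetyl)pyrrole
Product: 15, (E)-4-bromo-N-[3-(imidazo[1,2-a]pyrimidin-3-yl)allyl]-1H-pyrrole-2-carboxamide (masked hymenidin)
Conditions: Et3N (1.2 equiv), MeCN, rt
Reagents that add atoms: none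
Why: The same haloform-type amidation as step 9, and the aryl bromide is inert to these conditions.

Step 11
Reactants: 14, masked clathrodin (3 equiv); 15, masked hymenidin (1 equiv, limiting)
Product: 16, racemic all-trans heterodimer: N-{[(1R*,2R*,3S*,4S*)-2-{[(4-bromo-1H-pyrrole-2-carbonyl)amino]methyl}-3,4-bis(imidazo[1,2-a]pyrimidin-3-yl)cyclobutyl]methyl}-1H-pyrrole-2-carboxamide
Conditions: Ir(ppy)3 (1–2 mol%), 450 nm LEDs, degassed MeOH (0.2 M), rt; SiO2 then RP-HPLC to remove the two homodimers
Reagents that add atoms: none
Why: Triplet-sensitised intermolecular [2+2] photocycloaddition, in which the two CH(CH2N) carbons bond first to give a bis-heterobenzylic 1,4-diradical that closes head-to-head in the least hindered all-trans arrangement, so all four stereocentres are set relative to one another as a racemate, with the excess of 14 statistically channelling 15 into the heterodimer.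

Step 12
Reactants: 16, racemic heterodimer
Product: 17, the (1R,2R,3S,4S) enantiomer of 16 (C1 and C2 carry the pyrrole and bromopyrrole amidomethyl arms, C3 and C4 the heteroaryls)
Conditions: preparative chiral SFC, Chiralpak IC, CO2/MeOH (0.2% Et2NH); configuration assigned by anomalous-dispersion X-ray (Br)
Reagents that add atoms: none
Why: Chromatographic resolution of a neutral racemate on a polysaccharide chiral stationary phase fixes the absolute configuration without making or breaking bonds.

Step 13
Reactants: 17, enantiopure heterodimer
Product: 18, desbromosceptrin: N-{[(1R,2R,3S,4S)-3,4-bis(2-amino-1H-imidazol-5-yl)-2-{[(4-bromo-1H-pyrrole-2-carbonyl)amino]methyl}cyclobutyl]methyl}-1H-pyrrole-2-carboxamide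
Conditions: N2H4·H2O (excess), EtOH, 80 °C; RP-HPLC (0.1% TFA)
Reagents that add atoms: none (hydrazine leaves with the pyrimidine C3 unit as pyrazole)
Why: Hydrazinolytic cleavage of each pyrimidine ring leaves the former ring nitrogen as the exocyclic NH2 of a 2-aminoimidazole, under conditions that do not touch the secondary amides, the C–Br bond or the non-epimerisable cyclobutane centres.

## Compound list

1 | 2-aminopyrimidine | Nc1ncccn1 | starting material
2 | chloroacetaldehyde | ClCC=O | starting material
3 | imidazo[1,2-a]pyrimidine | c1cnc2nccn2c1 | intermediate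
4 | 3-bromoimidazo[1,2-a]pyrimidine | Brc1cnc2ncccn12 | intermediate
5 | propargylamine | C#CCN | starting material
6 | tert-butyl prop-2-yn-1-ylcarbamate | C#CCNC(=O)OC(C)(C)C | intermediate
7 | tert-butyl (E)-[3-(pinacolboryl)allyl]carbamate | CC(C)(C)OC(=O)NC/C=C/B1OC(C)(C)C(C)(C)O1 | intermediate
8 | tert-butyl (E)-[3-(imidazo[1,2-a]pyrimidin-3-yl)allyl]carbamate | CC(C)(C)OC(=O)NC/C=C/c1cnc2ncccn12 | intermediate
9 | (E)-3-(imidazo[1,2-a]pyrimidin-3-yl)prop-2-en-1-amine (free base) | NC/C=C/c1cnc2ncccn12 | intermediate
10 | pyrrole | c1cc[nH]c1 | starting material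
11 | trichloroacetyl chloride | ClC(=O)C(Cl)(Cl)Cl | starting material
12 | 2-(trichloroacetyl)pyrrole | O=C(c1ccc[nH]1)C(Cl)(Cl)Cl | intermediate
13 | 4-bromo-2-(trichloroacetyl)pyrrole | O=C(c1cc(Br)c[nH]1)C(Cl)(Cl)Cl | intermediate
14 | (E)-N-[3-(imidazo[1,2-a]pyrimidin-3-yl)allyl]-1H-pyrrole-2-carboxamide | O=C(NC/C=C/c1cnc2ncccn12)c1ccc[nH]1 | intermediate
15 | (E)-4-bromo-N-[3-(imidazo[1,2-a]pyrimidin-3-yl)allyl]-1H-pyrrole-2-carboxamide | O=C(NC/C=C/c1cnc2ncccn12)c1cc(Br)c[nH]1 | intermediate
16 | racemic all-trans heterodimer (relative configuration shown; one enantiomer drawn) | c1cnc2ncc([C@H]3[C@H](CNC(=O)c4ccc[nH]4)[C@@H](CNC(=O)c5cc(Br)c[nH]5)[C@@H]3c6cnc7ncccn67)n2c1 | intermediate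
17 | (1R,2R,3S,4S) heterodimer, single enantiomer | c1cnc2ncc([C@H]3[C@H](CNC(=O)c4ccc[nH]4)[C@@H](CNC(=O)c5cc(Br)c[nH]5)[C@@H]3c6cnc7ncccn67)n2c1 | intermediate
18 | desbromosceptrin | Nc1ncc([C@H]2[C@H](CNC(=O)c3ccc[nH]3)[C@@H](CNC(=O)c3cc(Br)c[nH]3)[C@@H]2c2cnc(N)[nH]2)[nH]1 | target

## Step count

Total steps: 13.
Longest linear sequence: 8 steps (steps 1, 2, 5, 6, 10, 11, 12, 13; compounds 1 → 3 → 4 → 8 → 9 → 15 → 16 → 17 → 18), which is 62% of the total.

## Steps most likely to fail

1. Step 11, the crossed [2+2]. The cross-selectivity is only statistical, head-to-tail or cis isomers and E/Z photoisomerisation compete, and the C–Br bond could be photoreduced. Fallback: abandon the hetero-coupling and photodimerise carbamate 8 instead, which has no cross-selectivity problem and gives a C2-symmetric head-to-head dimer. After resolution and Boc removal, the two homotopic amines are acylated one at a time, first with 12 (either amine gives the same mono-amide) and then with 13, followed by hydrazinolysis.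

2. Step 12, the resolution. Separation or throughput on the chiral phase may be poor, and half the material is lost at best. Fallback: set the absolute configuration by asymmetric synthesis of the cyclobutane core instead of by resolution. The prochiral 1,4-dimethyl-7-oxanorbornadiene-2,3-diester (2,5-dimethylfuran + dimethyl acetylenedicarboxylate) is desymmetrised with an esterase (chosen by screening for the monoester enantiomer that leads to 18), photoisomerised to the oxaquadricyclane and fragmented with acid to an enantioenriched all-trans 1,2-diacetylcyclobutane with differentiated carboxyl groups. The carboxyls are then converted into the two different amidomethyl arms and the acetyls into the aminoimidazoles.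

3. Step 13, the double hydrazinolysis. Cleavage of the two hindered imidazopyrimidines may be incomplete, or the amides may be attacked under forcing conditions. Fallback: change the masking strategy so that no hydrazine is needed. The 2-aminoimidazoles are built last from an all-trans cyclobutane bis(chloromethyl ketone) by amination and cyanamide condensation (or Boc-guanidine condensation followed by TFA).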